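The data come from a simulation for substances that don't exist.

The easy step comes first: one coupling partner makes one target, so coupling partner is the limiting reagent in the delta run, where 80.0 mM stands against 200 mM of substrate, and target there cannot pass 40.0% of the substrate charged. The question is how far below that bound it ends.

| flask | substrate | coupling partner | catalyst | target | time |
|---|---|---|---|---|---|
| eta | 100 mM | 80.0 mM | 5.00 mM |  |  |
| alpha | 100 mM | 80.0 mM | 5.00 mM | 50.0 mM |  |
| gamma | 200 mM | 80.0 mM | 5.00 mM |  |  |
| zeta | 100 mM | 120 mM | 5.00 mM |  |  |
| delta | 200 mM | 80.0 mM | 15.0 mM |  | 20 min |

| eta run: time / min | eta run: [target] / mM | alpha run: time / min | alpha run: [target] / mM | gamma run: time / min | gamma run: [target] / mM | zeta run: time / min | zeta run: [target] / mM |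
|---|---|---|---|---|---|---|---|
| 3.3 | 31.6 | 3.3 | 82.2 | 3.3 | 41.8 | 3.3 | 41.1 |
| 6.7 | 49.1 | 6.7 | 98.5 | 6.7 | 59.6 | 6.7 | 64.5 |
| 10 | 57.9 | 10 | 109.2 | 10 | 66.8 | 10 | 77.1 |
| 13 | 64.5 | 13 | 114.5 | 13 | 70.1 | 13 | 85.8 |
| 17 | 68.1 | 17 | 117.8 | 17 | 72.4 | 17 | 91.4 |
| 20 | 70.0 | 20 | 119.6 | 20 | 73.7 | 20 | 94.4 |

(standard deviation of a reading: 0.5 mM)

- the power of [coupling partner] that the first rate follows, about the charge of the eta run; measure it at two percent of substrate made into target
- the power of [substrate] that the first rate follows, about the charge of the eta run; measure it at two percent of substrate made into target (one fixed amount of target, the same in the runs compared)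
- target in the delta run at 20 min, as a share of the substrate charged

- Overall: substrate + coupling partner -> target, with catalyst as catalyst.
- Constant volume, constant temperature.
- The analysis sees a species whether free or bound.
- "The second partner" is coupling partner.
- An order is taken over about fifteen percent of the charge, up and down.

The early readings come first. Adding target changes little: the alpha run has made 32.2 mM by its first reading, against 31.6 mM in the eta run. Comparing first readings over the whole steps in charge gives me an order of 0.404 in [substrate] and 0.648 in [coupling partner]. I take these as rough values of the first-rate orders: each spans a whole step in charge and the time up to the first reading.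

Two readers then dispute the delta run. The plateau reader notes that the gamma run holds the same substrate and coupling partner and flattens near 73.7 mM, so the delta run should end at the same 36.9%. The clock reader treats the missing coupling partner as a leak racing the reaction.

The clock reader defines an emptying time, the charge of coupling partner over the early rate. For the gamma run, that early rate is 12.7 mM/min, so the emptying time is 6.32 min. The shortfall at the last reading is 6.30 mM. The leak constant, shortfall over charge times emptying time, is then 0.0125 /min.

I side with the clock. Scaling the emptying time with catalyst gives 2.11 min for the delta run, hence a shortfall of 2.10 mM and 38.9% of the substrate charged.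

The forecast, on the clock's side with a different number and different grounds, gives 0.68, 0.5 and 39.5%, holding that “partner should be nearly consumed before death matters”.

The simulation gives 0.72 in [coupling partner], 0.55 in [substrate], and 38.5% for the delta run.

    catalyst + substrate → catalyst-substrate complex (61.20 /M/min)
    catalyst-substrate complex + coupling partner → target + catalyst (35.52 /M/min)
    substrate + coupling partner → target (0.4368 /M/min)
    coupling partner → lost reagent (0.01938 /min)

In the delta run, the catalytic cycle and the step to lost reagent ran together while coupling partner was present, and target reached 77.0 mM at 20 min. That is 2.91 mM short of the coupling partner charge, against 2.10 mM reckoned and the 6.30 mM of the gamma run, so the plateau reading belongs to the gamma run at 5.00 mM of catalyst. For the eta run, the emptying time 8.35 min and the leak constant give 8.33 mM, while its last reading is 10.0 mM short. Its target was still rising there, from 68.1 mM to 70.0 mM.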